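## Retrosynthetic overview

1. Atom names follow phthalide numbering: unit A is unprimed (C1, O2, C3, C3a, C4–C7, C7a, butylidene C8), unit B is primed, and ring C is C6–C7'–C6'–C5'–C4'–C7. Both (Z)-butylidene lactones are made last: the ring A lactone by carbonylative cyclisation of a 2-pentanoyl enol triflate (C1 from CO), the ring B lactone by a 5-exo Heck closure that forms C3a'–C3'.
2. Enabling feature: in the unit B butenolide, C3' is bound to the lactone oxygen O2', so an (E)-pent-1-enyl ester of the C7a' carboxylic acid already holds C3' five atoms from C3a'. C3a'=C7a' sits on the alkene bridge of the bicyclo[2.2.2]octene as the enol triflate of a β-keto ester, flanked only by the bridgeheads C4' and C7', so no other cyclisation mode and no sp3 stereocentre is in play.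
3. The bicyclo[2.2.2]octene (bridgeheads C7', C4') comes from a Diels–Alder reaction of a ring C 2-silyloxydiene with tert-butyl (E)-3-nitroacrylate (nitro = masked C3a' ketone, ester = C1'), anti to the cis-fused ring A. C6'–OH comes from the diene's oxygenated carbon by reduction and inversion.
4. Rings A and C, with the C6 and C7 stereocentres, come from a catalytic enantioselective Diels–Alder reaction of cyclohex-2-enone with 2-(triisopropylsilyloxy)butadiene.
5. Order of ring formation: ring C onto ring A; bicyclo[2.2.2]octene (carbocycle of unit B); ring B lactone (key step); ring A lactone.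

Key step: step 15

Assumption: the (S)-configured oxazaborolidinium catalyst is taken to give the (4aR,8aS) adduct in step 2; if the sense of induction is the opposite, the (R)-catalyst is used.

## Route

Step 1
Reactants: 1 but-3-en-2-one
Product: 2 2-(triisopropylsilyloxy)buta-1,3-diene
Conditions: i-Pr3SiOTf, Et3N, CH2Cl2, 0 °C to rt
Reagents that add atoms: triisopropylsilyl trifluoromethanesulfonate CC(C)[Si](OS(=O)(=O)C(F)(F)F)(C(C)C)C(C)C
Why: O-silylation of the enone under soft enolisation (silyl dienol ether formation) should give the 2-silyloxydiene, no stereocentre being formed.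

Step 2
Reactants: 2 2-(triisopropylsilyloxy)buta-1,3-diene; 3 cyclohex-2-en-1-one
Product: 4 (4aR,8aS)-6-(triisopropylsilyloxy)-3,4,4a,5,8,8a-hexahydronaphthalen-1(2H)-one
Conditions: (S)-3,3-diphenyl-1-(2-methylphenyl)tetrahydro-1H,3H-pyrrolo[1,2-c][1,3,2]oxazaborole (20 mol %), HN(SO2CF3)2 (20 mol %), CH2Cl2, −78 to −20 °C
Reagents that add atoms: none
Why: Catalytic enantioselective Diels–Alder reaction with a chiral oxazaborolidinium Lewis acid bound to the enone oxygen; the CH2 terminus next to the silyloxy carbon bonds to the enone β-carbon (future C6), suprafacial addition makes the ring fusion cis, and the catalyst shields one enone face so that C6 and C7 are set in absolute terms.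

Step 3
Reactants: 4 (4aR,8aS)-6-(triisopropylsilyloxy)-3,4,4a,5,8,8a-hexahydronaphthalen-1(2H)-one
Product: 5 ethylene ketal of 4 (spiro-dioxolane at C7a; silyl enol ether kept)
Conditions: Me3SiOCH2CH2OSiMe3, Me3SiOTf (5 mol %), CH2Cl2, −78 °C; pyridine quench
Reagents that add atoms: 1,2-bis(trimethylsilyloxy)ethane C[Si](C)(C)OCCO[Si](C)(C)C
Why: Noyori ketalisation (Me3SiOTf-catalysed exchange with the bis-silyl ether of ethylene glycol) should protect the C7a ketone at −78 °C without hydrolysing the bulky silyl enol ether, and it removes the enolisable position next to C7.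

Step 4
Reactants: 5 ethylene ketal of 4
Product: 6 cis-fused enone ketal (C6' ketone; C5'=C4'; C7a ketal)
Conditions: Pd(OAc)2 (1.05 equiv), MeCN, rt to 40 °C
Reagents that add atoms: none
Why: Saegusa–Ito oxidation: Pd(OAc)2 converts the silyl enol ether into a palladium enolate whose β-hydride elimination towards C4' should give the C5'=C4' enone regiospecifically.

Step 5
Reactants: 6 cis-fused enone ketal
Product: 7 2-(trimethylsilyloxy)-1,3-diene of ring C (C7'=C6'(OSiMe3)–C5'=C4')
Conditions: LiN(i-Pr)2, THF, −78 °C; Me3SiCl; non-aqueous work-up, used crude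
Reagents that add atoms: chlorotrimethylsilane C[Si](C)(C)Cl
Why: Kinetic deprotonation at the α'-methylene C7' with a lithium amide at −78 °C and O-silylation (silyl dienol ether formation) should give the cross-conjugated diene, the γ-hydrogen at C7 not being removed under kinetic control.

Step 6
Reactants: 8 tert-butyl acrylate
Product: 10 tert-butyl (E)-3-nitroacrylate, via iodo nitro ester 9 (not isolated)
Conditions: N2O4, I2, Et2O, 0 °C; then NaOAc, Et2O, 0 °C to rt
Reagents that add atoms: dinitrogen tetroxide [O-][N+](=O)[N+](=O)[O-]
Why: Nitro-iodination of the acrylate followed by base-induced loss of HI, the standard preparation of β-nitroacrylates, should give the E isomer.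

Step 7
Reactants: 7 2-(trimethylsilyloxy)-1,3-diene of ring C; 10 tert-butyl (E)-3-nitroacrylate
Product: 12 tricyclic nitro keto ester (C6' ketone; C3a' nitro; C7a' tert-butyl ester; C7a ketal), via silyl enol ether cycloadduct 11 (not isolated)
Conditions: toluene, 0 °C to rt; then 0.5 M aqueous citric acid, THF, 0 °C
Reagents that add atoms: none
Why: Diels–Alder reaction of a 2-silyloxydiene with a β-nitroacrylate: the nitro group dominates the orientation so that the ester-bearing carbon (C7a') bonds to the nucleophilic terminus C7' and the nitro-bearing carbon (C3a') to C4', the dienophile adds to the diene face opposite to the cis-fused ring A and its spiro-ketal (setting C7' and C4' and placing ring A syn to the future C5'–C6' bridge), and the endo/exo outcome at C7a' and C3a' does not matter because both become trigonal in steps 8 and 9; mild acid then hydrolyses the silyl enol ether to the C6' ketone.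

Step 8
Reactants: 12 tricyclic nitro keto ester
Product: 14 tricyclic β-keto ester (C3a' ketone and C7a' tert-butyl ester, drawn as the enol; C6' ketone; C7a ketal), via sodium nitronate 13 (not isolated)
Conditions: NaOMe (1.05 equiv), MeOH/THF, −20 to 0 °C; then aqueous TiCl3, NH4OAc (pH 5–6), 0 °C to rt
Reagents that add atoms: water O
Why: Nef reaction in its TiCl3 (McMurry) form: one equivalent of methoxide converts the most acidic C–H (α to nitro) into the nitronate, which does not eliminate nitrite, and reduction to the imine followed by hydrolysis should give the C3a' ketone, erasing the C3a' and C7a' configurations.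

Step 9
Reactants: 14 tricyclic β-keto ester
Product: 15 enol triflate (C3a'–OTf; C7a'–CO2t-Bu; C6' ketone; C7a ketal)
Conditions: (CF3SO2)2O, i-Pr2NEt, CH2Cl2, −78 °C
Reagents that add atoms: trifluoromethanesulfonic anhydride O=S(=O)(OS(=O)(=O)C(F)(F)F)C(F)(F)F
Why: Enol triflate formation from the β-keto ester, the only carbonyl unit that is enolised by an amine base at −78 °C, fixes the C7a'=C3a' double bond and makes C3a' the electrophilic partner for the key step.

Step 10
Reactants: 15 enol triflate
Product: 16 C6' alcohol with OH syn to the ring A bridge (C6' epimer of the target pattern)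
Conditions: NaBH4, CeCl3·7H2O, MeOH, −78 °C
Reagents that add atoms: none
Why: Luche reduction: hydride should add to the C6' carbonyl from the face next to the trigonal C7a'=C3a' bridge, the other face being covered by C5H2 of ring A, which gives OH syn to the ring A bridge and leaves the vinyl triflate and the ester untouched.

Step 11
Reactants: 16 C6' alcohol with OH syn to the ring A bridge
Product: 19 C6' alcohol with OH syn to the C7a'=C3a' bridge (configuration of the target), via triflate 17 (not isolated), via nitrite ester 18 (not isolated)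
Conditions: (CF3SO2)2O, pyridine, CH2Cl2, −20 °C; then n-Bu4NNO2, toluene, rt; aqueous work-up
Reagents that add atoms: tetrabutylammonium nitrite CCCC[N+](CCCC)(CCCC)CCCC.[O-]N=O
Why: Lattrell–Dax inversion: the secondary triflate is displaced by the oxygen of nitrite in an SN2 reaction from the open face next to the trigonal bridge and the nitrite ester is hydrolysed on work-up, which sets C6' as in the target; E2 elimination is disfavoured because the rigid bicycle offers no antiperiplanar β-hydrogen.

Step 12
Reactants: 19 C6' alcohol with OH syn to the C7a'=C3a' bridge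
Product: 20 C6' triisopropylsilyl ether
Conditions: i-Pr3SiOTf, 2,6-lutidine, CH2Cl2, 0 °C to rt
Reagents that add atoms: triisopropylsilyl trifluoromethanesulfonate CC(C)[Si](OS(=O)(=O)C(F)(F)F)(C(C)C)C(C)C
Why: Silyl ether formation with a silyl triflate and a hindered non-nucleophilic base, chosen so that nothing adds to the β-triflyloxy enoate; the triisopropylsilyl ether is expected to survive the acid of step 13.

Step 13
Reactants: 20 C6' triisopropylsilyl ether
Product: 21 keto acid (C7a'–CO2H; C3a'–OTf; C7a ketone; C6'–OSi(i-Pr)3)
Conditions: CF3CO2H/CH2Cl2 (1:4), 0 °C to rt; then H2O, rt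
Reagents that add atoms: water O
Why: Acidolysis: the tert-butyl ester is cleaved through the tert-butyl cation and the dioxolane is hydrolysed by the aqueous acid, while the vinyl triflate and the secondary triisopropylsilyl ether are stable to CF3CO2H.

Step 14
Reactants: 21 keto acid; 22 (E)-pent-1-enylboronic acid
Product: 23 (E)-pent-1-enyl ester of 21 (Heck precursor)
Conditions: Cu(OAc)2 (20 mol %), pyridine, 4 Å molecular sieves, O2 (1 atm), CH2Cl2, rt
Reagents that add atoms: none
Why: Chan–Lam–Evans-type copper-catalysed oxidative O-alkenylation of a carboxylic acid with an alkenylboronic acid, which proceeds with retention of the E geometry and gives the enol ester that ties C3' to O2'.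

Step 15
Reactants: 23 (E)-pent-1-enyl ester of 21
Product: 24 ring B (Z)-butylidene butenolide (C7a ketone; C6'–OSi(i-Pr)3)
Conditions: Pd(OAc)2 (10 mol %), Ph2P(CH2)3PPh2 (12 mol %), 1,2,2,6,6-pentamethylpiperidine, MeCN, 70 °C
Reagents that add atoms: none
Why: Proposed new method: Oxidative addition of zerovalent palladium into the C3a'–OTf bond gives a cationic, halide-free vinylpalladium species, which adds syn across the tethered enol ester C3'=C8' bond in the 5-exo-trig mode with C3a' bonding to the oxygen-bearing carbon C3' (the only ring size open to the five-atom tether and also the electronically preferred α-attack of cationic palladium on enol ethers and esters); syn β-hydride elimination of C3'–H then gives the exocyclic C3'=C8' bond and closes the ring B lactone. The closest known reactions are the cationic-pathway Heck α-arylation and α-vinylation of vinyl ethers and vinyl esters with triflates and the 5-exo Heck cyclisation of N-vinyl 2-halobenzamides to 3-methyleneisoindolinones; the ester-tethered enol ester case is not documented. No sp3 stereocentre is made; the olefin geometry is substrate-controlled, since syn insertion followed by syn β-hydride elimination translates the E enol ester into the Z alkylidene (propyl cis to O2'), which is also the thermodynamically preferred isomer, so any palladium hydride re-addition should funnel towards it. The step needs β-hydride elimination from C3' to beat β-acyloxy elimination (which would reopen the lactone to a dienoic acid) and elimination towards C9'; the halide-free cationic manifold favours β-hydride over β-acyloxy elimination, conjugation with the C7a'=C3a'–C1'=O unit favours loss of the C3' hydrogen, and the amine removes the palladium hydride irreversibly. The extended ester conformer equilibrates with the reactive folded one at 70 °C, and the vinylpalladium intermediate, flanked only by the bridgehead C4', has no faster exit.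

Step 16
Reactants: 24 ring B (Z)-butylidene butenolide; 25 pentanoyl chloride
Product: 26 ring A 1,3-diketone (pentanoyl at C3a; drawn as the C7a enol)
Conditions: MgBr2·OEt2, i-Pr2NEt, CH2Cl2, 0 °C to rt
Reagents that add atoms: none
Why: Soft-enolisation C-acylation of a ketone (MgBr2·OEt2 with a tertiary amine): acylation should occur at the methylene C3a and not at the methine C7 because only the methylene product is stabilised as its magnesium diketonate, and the conditions are mild enough for the ring B enol lactone.

Step 17
Reactants: 26 ring A 1,3-diketone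
Product: 27 ring A enol triflate (C7a–OTf; C3a–pentanoyl)
Conditions: (CF3SO2)2O, i-Pr2NEt, CH2Cl2, −78 °C
Reagents that add atoms: trifluoromethanesulfonic anhydride O=S(=O)(OS(=O)(=O)C(F)(F)F)C(F)(F)F
Why: O-Triflation of the endocyclic enol of the 2-acylcyclohexanone (the enol form favoured in six-membered rings) should give the ring enol triflate at C7a conjugated with the pentanoyl ketone.

Step 18
Reactants: 27 ring A enol triflate
Product: 28 C6' triisopropylsilyl ether of the target
Conditions: Pd(PPh3)4 (5 mol %), CO (1 atm), Et3N, MeCN, 60 °C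
Reagents that add atoms: carbon monoxide [C-]#[O+]
Why: Palladium-catalysed carbonylative cyclisation of a β-triflyloxy enone: oxidative addition of zerovalent palladium at C7a, CO insertion to the acylpalladium species (C1) and O-acylation of the amine-generated enol of the pentanoyl ketone close the ring A lactone, the Z alkylidene (propyl away from C4) being the kinetically and thermodynamically preferred geometry.

Step 19
Reactants: 28 C6' triisopropylsilyl ether of the target
Product: 29 CNP0289078.1
Conditions: HF·pyridine, THF, 0 °C to rt
Reagents that add atoms: none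
Why: Fluoride-mediated cleavage of the silyl ether under acidic, non-nucleophilic conditions that should leave both enol lactones intact; no stereocentre is touched.

## Compound list

1 | but-3-en-2-one (methyl vinyl ketone) | CC(=O)C=C | starting material
2 | 2-(triisopropylsilyloxy)buta-1,3-diene | C=CC(=C)O[Si](C(C)C)(C(C)C)C(C)C | intermediate
3 | cyclohex-2-en-1-one | O=C1C=CCCC1 | starting material
4 | (4aR,8aS)-6-(triisopropylsilyloxy)-3,4,4a,5,8,8a-hexahydronaphthalen-1(2H)-one; cis-fused rings A and C | O=C2CCC[C@@H]1CC(O[Si](C(C)C)(C(C)C)C(C)C)=CC[C@H]21 | intermediate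
5 | ethylene ketal of 4 (spiro-1,3-dioxolane at C7a; same cis ring fusion) | O1CCOC12CCC[C@@H]3CC(O[Si](C(C)C)(C(C)C)C(C)C)=CC[C@H]23 | intermediate
6 | cis-fused enone ketal: C6' ketone, C5'=C4', C7a spiro-dioxolane | O1CCOC12CCC[C@@H]3CC(=O)C=C[C@H]23 | intermediate
7 | trimethylsilyl dienol ether of 6: C7'=C6'(OSiMe3)–C5'=C4' | O1CCOC12CCC[C@@H]3C=C(O[Si](C)(C)C)C=C[C@H]23 | intermediate
8 | tert-butyl acrylate | C=CC(=O)OC(C)(C)C | starting material
9 | tert-butyl 2-iodo-3-nitropropanoate (racemic) | [O-][N+](=O)CC(I)C(=O)OC(C)(C)C | intermediate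
10 | tert-butyl (E)-3-nitroacrylate | [O-][N+](=O)/C=C/C(=O)OC(C)(C)C | intermediate
11 | Diels–Alder adduct as silyl enol ether: bicyclo[2.2.2]octene with bridgeheads C7' and C4'; C6'(OSiMe3)=C5'; C7a'–CO2t-Bu and C3a'–NO2 trans (nitro syn to the C5'–C6' bridge, expected major isomer); ring A cis-fused at C6–C7 on the side of the C5'–C6' bridge; C7a ketal | O1CCOC12CCC[C@@H]3[C@H]4[C@@H](C(=O)OC(C)(C)C)[C@H]([N+](=O)[O-])[C@H](C=C4O[Si](C)(C)C)[C@H]23 | intermediate
12 | tricyclic nitro keto ester: as 11 with C6' ketone and C5'H2 | O1CCOC12CCC[C@@H]3[C@H]4[C@@H](C(=O)OC(C)(C)C)[C@H]([N+](=O)[O-])[C@H](CC4=O)[C@H]23 | intermediate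
13 | sodium nitronate of 12 (C3a'=NO2Na) | [Na+].O1CCOC12CCC[C@@H]3[C@H]4[C@@H](C(=O)OC(C)(C)C)C(=[N+]([O-])[O-])[C@H](CC4=O)[C@H]23 | intermediate
14 | tricyclic β-keto ester: C3a' ketone and C7a'–CO2t-Bu (keto–enol mixture, drawn as the C7a'=C3a' enol); C6' ketone; C7a ketal | O1CCOC12CCC[C@@H]3[C@H]4C(C(=O)OC(C)(C)C)=C(O)[C@H](CC4=O)[C@H]23 | intermediate
15 | enol triflate: C7a'(CO2t-Bu)=C3a'(OTf); C6' ketone; C7a ketal | O1CCOC12CCC[C@@H]3[C@H]4C(C(=O)OC(C)(C)C)=C(OS(=O)(=O)C(F)(F)F)[C@H](CC4=O)[C@H]23 | intermediate
16 | C6' alcohol of 15 with OH syn to the ring A (C6–C7) bridge and anti to the C7a'=C3a' bridge | O1CCOC12CCC[C@@H]3[C@H]4C(C(=O)OC(C)(C)C)=C(OS(=O)(=O)C(F)(F)F)[C@H](C[C@H]4O)[C@H]23 | intermediate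
17 | C6' triflate of 16 (same C6' configuration) | O1CCOC12CCC[C@@H]3[C@H]4C(C(=O)OC(C)(C)C)=C(OS(=O)(=O)C(F)(F)F)[C@H](C[C@H]4OS(=O)(=O)C(F)(F)F)[C@H]23 | intermediate
18 | C6' nitrite ester (inverted; O syn to the C7a'=C3a' bridge) | O1CCOC12CCC[C@@H]3[C@H]4C(C(=O)OC(C)(C)C)=C(OS(=O)(=O)C(F)(F)F)[C@H](C[C@@H]4ON=O)[C@H]23 | intermediate
19 | C6' alcohol with OH syn to the C7a'=C3a' bridge (target configuration); C3a'–OTf; C7a'–CO2t-Bu; C7a ketal | O1CCOC12CCC[C@@H]3[C@H]4C(C(=O)OC(C)(C)C)=C(OS(=O)(=O)C(F)(F)F)[C@H](C[C@@H]4O)[C@H]23 | intermediate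
20 | C6' triisopropylsilyl ether of 19 | O1CCOC12CCC[C@@H]3[C@H]4C(C(=O)OC(C)(C)C)=C(OS(=O)(=O)C(F)(F)F)[C@H](C[C@@H]4O[Si](C(C)C)(C(C)C)C(C)C)[C@H]23 | intermediate
21 | keto acid: C7a'–CO2H; C3a'–OTf; C6'–OSi(i-Pr)3; ring A C7a ketone | O=C2CCC[C@@H]1[C@H]3C(C(=O)O)=C(OS(=O)(=O)C(F)(F)F)[C@H](C[C@@H]3O[Si](C(C)C)(C(C)C)C(C)C)[C@H]21 | intermediate
22 | (E)-pent-1-enylboronic acid | CCC/C=C/B(O)O | starting material
23 | (E)-pent-1-enyl ester of 21 | O=C2CCC[C@@H]1[C@H]3C(C(=O)O/C=C/CCC)=C(OS(=O)(=O)C(F)(F)F)[C@H](C[C@@H]3O[Si](C(C)C)(C(C)C)C(C)C)[C@H]21 | intermediate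
24 | ring B (Z)-butylidene butenolide fused at C7a'=C3a'; C6'–OSi(i-Pr)3; ring A C7a ketone | O=C2CCC[C@@H]1[C@H]3C4=C(/C(=C/CCC)OC4=O)[C@H](C[C@@H]3O[Si](C(C)C)(C(C)C)C(C)C)[C@H]21 | intermediate
25 | pentanoyl chloride | CCCCC(Cl)=O | starting material
26 | ring A 1,3-diketone of 24: pentanoyl at C3a, drawn as the C7a enol | OC2=C(C(=O)CCCC)CC[C@@H]1[C@H]3C4=C(/C(=C/CCC)OC4=O)[C@H](C[C@@H]3O[Si](C(C)C)(C(C)C)C(C)C)[C@H]21 | intermediate
27 | ring A enol triflate: C7a(OTf)=C3a–C(=O)Bu | FC(F)(F)S(=O)(=O)OC2=C(C(=O)CCCC)CC[C@@H]1[C@H]3C4=C(/C(=C/CCC)OC4=O)[C@H](C[C@@H]3O[Si](C(C)C)(C(C)C)C(C)C)[C@H]21 | intermediate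
28 | C6' triisopropylsilyl ether of the target (both Z-butylidene butenolides in place) | CCC/C=C1\OC(=O)C2=C1CC[C@@H]1[C@H]3C4=C(/C(=C/CCC)OC4=O)[C@H](C[C@@H]3O[Si](C(C)C)(C(C)C)C(C)C)[C@H]21 | intermediate
29 | CNP0289078.1 | CCC/C=C1\OC(=O)C2=C1CC[C@@H]1[C@H]3C4=C(/C(=C/CCC)OC4=O)[C@H](C[C@@H]3O)[C@H]21 | target

## Step count and risks

Total step count: 19. Longest linear sequence: 18 steps (steps 1–5 and 7–19 from but-3-en-2-one; step 6 is a one-step side branch that prepares dienophile 10).

Steps most likely to fail:

1. Step 15 (Proposed new method). After the 5-exo insertion the alkylpalladium intermediate may lose the β-acyloxy group instead of the β-hydrogen, which reopens the lactone to a dienoic acid. The ester may also stay in its extended conformation, so that reduction or oligomerisation of the vinylpalladium species takes over. Fallback with known chemistry: setting out from acid 21, Sonogashira coupling with pent-1-yne (PdCl2(PPh3)2, CuI, Et3N, MeCN, rt) gives the enynoic acid F1. AgNO3-catalysed 5-exo-dig lactonisation (acetone, rt; anti-oxymetallation then protodemetallation, Z-selective) then gives butenolide 24, where the route is rejoined.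

2. Step 8. Base-induced loss of nitrous acid through the ester α-carbanion may compete with nitronate formation and give the conjugated ester instead of the ketone. Fallback: setting out from 12, the nitro group is reduced to the oxime F2 with SnCl2·2H2O, PhSH and Et3N in MeCN, which needs no strongly basic nitronate generation. Transoximation with aqueous glyoxylic acid in AcOH then gives β-keto ester 14, where the route is rejoined.

3. Step 11. The secondary triflate next to the bridgehead may ionise and undergo a skeletal shift, or substitution may be too slow. Fallback: setting out from 16, a Mitsunobu reaction with formic acid (PPh3, diisopropyl azodicarboxylate, THF/toluene, 0 °C to rt) gives the inverted formate F3 without a free carbocation. KHCO3 in MeOH at 0 °C then removes the formyl group to give alcohol 19, where the route is rejoined.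

Further compounds
F1 | step 15 | enynoic acid: C7a'–CO2H and C3a'–pent-1-ynyl on the alkene bridge; C6'–OSi(i-Pr)3; ring A C7a ketone | O=C2CCC[C@@H]1[C@H]3C(C(=O)O)=C(C#CCCC)[C@H](C[C@@H]3O[Si](C(C)C)(C(C)C)C(C)C)[C@H]21
F2 | step 8 | oxime of the C3a' ketone (from 12; oxime geometry not fixed; C7a' as in 12) | O1CCOC12CCC[C@@H]3[C@H]4[C@@H](C(=O)OC(C)(C)C)C(=NO)[C@H](CC4=O)[C@H]23
F3 | step 11 | C6' formate with O syn to the C7a'=C3a' bridge (inverted relative to 16) | O1CCOC12CCC[C@@H]3[C@H]4C(C(=O)OC(C)(C)C)=C(OS(=O)(=O)C(F)(F)F)[C@H](C[C@@H]4OC=O)[C@H]23
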